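Neighbouring flasks share one charge and differ in what is fed, and when.

the same everywhere: protic impurity 0.0150 M; time 10 h
- gamma: starting material 0.050 M (fed, over 8.0 h); partner 0.200 M; all else is in the flask from the start; the feed brings no volume worth counting
- theta: starting material 0.050 M; partner 0.200 M; everything together at the start
- epsilon: starting material 0.050 M; partner 0.200 M (fed, over 8.0 h); all else is in the flask from the start; the feed brings no volume worth counting

    starting material + partner → target (k1 = 1.47 M⁻¹ h⁻¹)
    starting material + partner → isomer of the product (k2 = 1.48 M⁻¹ h⁻¹)
    starting material + partner → second isomer (k3 = 1.26 M⁻¹ h⁻¹)
    partner → decomposed reagent (k4 = 0.302 h⁻¹)
    partner + protic impurity → quenched reagent (k5 = 24.7 M⁻¹ h⁻¹)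

* the flask with the highest amount of target, in percent of the starting material charged ("all alike" if they lie within 1.5 percentage points) (gamma / theta / epsilon / all alike)
* final target, as a percentage of the starting material charged, in gamma
* final target, as a percentage of the starting material charged, in theta
* final target, as a percentage of the starting material charged, in epsilon

The product steps use the same pair, so target is a fixed share of starting material consumed, the selectivity: 34.9%. Starting material falls pseudo-first-order under the partner concentration, so conversion follows partner's time integral, its exposure, with summed constant 4.21 M⁻¹ h⁻¹. With the whole partner charge present, the impurity itself vanishes with time constant 0.202 h, shorter than partner's decomposition time constant 3.31 h, so we strike the impurity's charge first. The remainder over the decomposition constant is the partner budget: 36.8 M·min.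

For theta, spending no partner on starting material gives a ceiling: conversion 92.4%, target 32.2%. For a floor, we spend the whole starting charge and leave at most 9.03 mM of partner unused, giving conversion 82.7%. Feeding each conversion back as the spend tightens the bracket: ceiling conversion 86.5%, floor 84.3%. Theta's target therefore lies between 29.4% and 30.2%.

Gamma's feed lasts 2.42 partner time constants, and a parcel fed at any moment meets at most the budget shrunk by partner's decay up to that moment. Averaged over the feed, the summed constant times that exposure is at most 0.972, and since conversion bends downward with exposure, gamma's conversion is at most 62.2% and its target at most 21.7%. That ceiling lies below theta's floor, so gamma ends below theta. We leave epsilon without a bracket.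

The forecast names theta, with 14.7% for gamma, 29.8% for theta and 27.9% for epsilon, on the ground that “all three routes share the same split”.

The simulation gives theta first at 29.8%, inside our bracket, then epsilon at 28.0% and gamma at 14.6%. Gamma's value stands below its ceiling of 21.7%. The neighbour of gamma with 0.80 M of partner has budget 156 M·min, larger than gamma's. The same average over the feed is at most 4.13, so its conversion is at most 98.4% and its target at most 34.4%. That neighbour ends at 10.0 h holding 19.3% of starting material and 28.2% of target, less than that ceiling.

The constants were chosen freely.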